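## Retrosynthetic overview

- The route rests on the cyclopentene C1–C5, with C1 (CH2OAc), C2 (CHO) and the C3 stereocentre carrying C1′ (CH–CHO). It is a ring-contracted p-menthane: C3/C1′ are C5 and the isopropenyl carbon of (S)-carvone, C2 and its formyl carbon are C6 and the ketone carbon, and C1 with its CH2OAc is C2 with its methyl.
- Key disconnection: the C1–C2 ring bond, made by Favorskii contraction of the silylated carvone chlorohydrin 4 to cyclopentanecarboxylate 6. This is the only ring-forming event.
- Elimination and conjugation then give enoate 10. The C1 methyl is oxidised through the silyl dienolate (γ-bromination, then PMB ether). The side chain is built at C2′–C3′ by ene chlorination of the isopropenyl group, geranyl sulfone alkylation and Pd-catalysed desulfonylation.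
- C1′ is set by substrate-controlled hydroboration of the 1,1-disubstituted alkene.
- A hydride that reduces the C2 ester would also cleave an acetate. The C1 oxygen is therefore carried as a PMB ether and exchanged for acetate while the other two carbinols are silylated; the two aldehydes are unveiled last.

Key step: step 4

Remark on the chemistry: in 6 the C2 methyl is taken as cis to the silyloxy group (inversion at the C–Cl carbon, protonation with retention). The anti-elimination of step 7 relies on this; C1 and C2 of 6 are otherwise of no consequence, because step 7 removes both centres.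

## Route

Step 1
Reactants: 1 (S)-(+)-carvone
Product: 2 (1S,4S,6S)-1-methyl-4-(prop-1-en-2-yl)-7-oxabicyclo[4.1.0]heptan-2-one
Conditions: 30% aq. H2O2, NaOH (cat.), MeOH, 0 °C
Reagents that add atoms: hydrogen peroxide, OO
Why: Weitz–Scheffer nucleophilic epoxidation of the enone only, the hydroperoxide adding axially anti to the C5 isopropenyl group so that the epoxide is trans to it.

Step 2
Reactants: 2 carvone epoxide
Product: 3 (2R,3S,5S)-2-chloro-3-hydroxy-2-methyl-5-(prop-1-en-2-yl)cyclohexan-1-one
Conditions: LiCl, CF3CO2H, THF, 0 → 23 °C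
Reagents that add atoms: lithium chloride, [Li+].[Cl-]
Why: Acid-assisted trans-diaxial opening of the α,β-epoxy ketone by chloride at the tertiary α-carbon with inversion, a known conversion of carvone oxide that leaves chlorine cis and hydroxyl trans to the isopropenyl group.

Step 3
Reactants: 3 chlorohydrin
Product: 4 (2R,3S,5S)-3-[(tert-butyldimethylsilyl)oxy]-2-chloro-2-methyl-5-(prop-1-en-2-yl)cyclohexan-1-one
Conditions: TBSOTf, 2,6-lutidine, CH2Cl2, −78 → 0 °C
Reagents that add atoms: tert-butyldimethylsilyl trifluoromethanesulfonate, CC(C)(C)[Si](C)(C)OS(=O)(=O)C(F)(F)F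
Why: Silylation of the secondary alcohol with a silyl triflate and a hindered pyridine base, which blocks re-closure of the chlorohydrin to the epoxide under the basic conditions of step 4.

Step 4
Reactants: 4 silylated chlorohydrin
Product: 6 methyl (1S,2R,3S,5S)-3-[(tert-butyldimethylsilyl)oxy]-2-methyl-5-(prop-1-en-2-yl)cyclopentane-1-carboxylate, via cyclopropanone 5 (not isolated)
Conditions: NaOMe, MeOH, 0 → 23 °C
Reagents that add atoms: sodium methoxide, [Na+].[O-]C
Why: Methoxide removes a C6 proton (C2 is quaternary, so only this enolate can form) and the enolate carbon displaces the axial C2 chloride with inversion in a 3-exo-tet closure, which makes the C2–C6 bond of the future five-membered ring and gives cyclopropanone 5. Methoxide then adds to the strained carbonyl and the resulting alkoxide opens by cleavage of the bond between the carbonyl carbon and the methyl-bearing carbon, so the ester ends on the former C6 next to the isopropenyl-bearing carbon. This is the Favorskii rearrangement, a known reaction of carvone-derived 2-chloro-3-alkoxy ketones. The cyclopentane is closed by ring contraction, that is intramolecular enolate C-alkylation followed by loss of the one-carbon bridge as the ester, and not by a separate cyclisation. C3 and C5 of 6 are carried over unchanged from 4, whereas C1 and C2 are new, fixed by the inversion at the C–Cl carbon and by protonation with retention, and both disappear in step 7. The step needs the cyclopropanone to open toward the methyl-bearing carbon, which the inductive pull of the adjacent C–O bond on the developing carbanion secures, and it needs the chlorohydrin not to revert to the epoxide, which the silyl ether secures.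

Step 5
Reactants: 6 silyl ether ester
Product: 7 methyl (1S,2R,3S,5S)-3-hydroxy-2-methyl-5-(prop-1-en-2-yl)cyclopentane-1-carboxylate
Conditions: 48% aq. HF, MeCN, 0 → 23 °C
Reagents that add atoms: none
Why: Acidic fluoride desilylation of the secondary silyl ether, which leaves the ester and the isopropenyl group alone; the hydroxyl and ester are trans across the ring, so no lactone can form.

Step 6
Reactants: 7 hydroxy ester
Product: 8 methyl (1S,2R,3S,5S)-3-(methanesulfonyloxy)-2-methyl-5-(prop-1-en-2-yl)cyclopentane-1-carboxylate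
Conditions: MsCl, Et3N, CH2Cl2, 0 °C
Reagents that add atoms: methanesulfonyl chloride, CS(=O)(=O)Cl
Why: O-sulfonylation of the secondary alcohol with retention, installing the leaving group for the elimination.

Step 7
Reactants: 8 mesylate
Product: 10 methyl (5R)-2-methyl-5-(prop-1-en-2-yl)cyclopent-1-ene-1-carboxylate, via deconjugated ester 9 (not isolated)
Conditions: DBU, PhMe, 110 °C
Reagents that add atoms: none
Why: E2 anti-elimination removes the tertiary C2–H, which is trans to the mesylate, to give the trisubstituted alkene 9 (Zaitsev), and DBU then shifts the double bond through the dienolate into conjugation with the ester; C5–H is not on that path, so the stereocentre is kept.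

Step 8
Reactants: 10 enoate
Product: 13 methyl (5R)-2-(bromomethyl)-5-(prop-1-en-2-yl)cyclopent-1-ene-1-carboxylate, via lithium dienolate 11 (not isolated), via silyl ketene acetal 12 (not isolated)
Conditions: LiN(i-Pr)2, DMPU, THF, −78 °C; Me3SiCl, −78 °C; volatiles removed; NBS, THF, −78 °C
Reagents that add atoms: N-bromosuccinimide, O=C1CCC(=O)N1Br
Why: Kinetic γ-deprotonation at the methyl group syn to the ester gives the exocyclic dienolate, O-silylation gives the silyl dienol ether, and the soft bromine electrophile attacks its unhindered terminal carbon (vinylogous, γ-selective halogenation of O-silyl dienolates), restoring the conjugated ester; the isopropenyl group is far less nucleophilic than the ketene acetal.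

Step 9
Reactants: 13 allylic bromide
Product: 14 methyl (5R)-2-{[(4-methoxyphenyl)methoxy]methyl}-5-(prop-1-en-2-yl)cyclopent-1-ene-1-carboxylate
Conditions: 4-methoxybenzyl alcohol, NaH, THF, 0 °C; then 13, −20 → 0 °C
Reagents that add atoms: 4-methoxybenzyl alcohol, COc1ccc(CO)cc1
Why: Williamson etherification, the SN2 displacement at the primary allylic bromide being much faster than attack of the alkoxide on the hindered, conjugated ester.

Step 10
Reactants: 14 PMB ether
Product: 15 methyl (5S)-5-(3-chloroprop-1-en-2-yl)-2-{[(4-methoxyphenyl)methoxy]methyl}cyclopent-1-ene-1-carboxylate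
Conditions: Ca(OCl)2, CO2 (solid), CH2Cl2/H2O, 0 °C
Reagents that add atoms: calcium hypochlorite, [Ca+2].[O-]Cl.[O-]Cl
Why: Ene-type allylic chlorination by hypochlorous acid, in which chlorine adds to the terminal carbon of the isopropenyl group and a methyl proton is lost to give the 2-substituted allyl chloride; the ring alkene is deactivated by the ester and the ring stereocentre is not touched (its descriptor changes only through the priority of CH2Cl).

Step 11
Reactants: 16 geranyl bromide
Product: 17 geranyl phenyl sulfone, {[(2E)-3,7-dimethylocta-2,6-dien-1-yl]sulfonyl}benzene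
Conditions: PhSO2Na, DMF, 23 °C
Reagents that add atoms: sodium benzenesulfinate, [Na+].[O-]S(=O)c1ccccc1
Why: S-alkylation of the sulfinate by SN2 at the primary allylic bromide, which keeps the E alkene.

Step 12
Reactants: 15 allylic chloride; 17 geranyl phenyl sulfone
Product: 19 methyl (5R)-5-[(5E)-4-(benzenesulfonyl)-6,10-dimethylundeca-1,5,9-trien-2-yl]-2-{[(4-methoxyphenyl)methoxy]methyl}cyclopent-1-ene-1-carboxylate (both epimers at the sulfonyl carbon), via lithiated sulfone 18 (not isolated)
Conditions: 17, n-BuLi, THF, −78 °C; then 15, DMPU, −78 → 0 °C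
Reagents that add atoms: none
Why: Alkylation of the α-sulfonyl carbanion at the primary allylic chloride forms the C2′–C3′ bond (the 2-substituted allyl unit is symmetric, so SN2 and SN2′ give the same product), the hindered tetrasubstituted methyl enoate being slow toward this stabilised anion at low temperature; the new sulfonyl-bearing centre is removed in step 13.

Step 13
Reactants: 19 sulfone ester
Product: 20 [(5R)-5-[(5E)-6,10-dimethylundeca-1,5,9-trien-2-yl]-2-{[(4-methoxyphenyl)methoxy]methyl}cyclopent-1-en-1-yl]methanol
Conditions: LiBHEt3 (excess), PdCl2[Ph2P(CH2)3PPh2] (cat.), THF, 0 → 23 °C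
Reagents that add atoms: none
Why: Pd-catalysed reductive desulfonylation of the allylic sulfone, in which zerovalent palladium formed in situ ionises the C–S bond and hydride is delivered to the less substituted allyl terminus so that the trisubstituted alkene stays in place and E, while the same hydride reduces the conjugated methyl ester in a 1,2 sense to the allylic alcohol.

Step 14
Reactants: 20 trienol
Product: 21 (2S,5E)-2-[(1R)-2-(hydroxymethyl)-3-{[(4-methoxyphenyl)methoxy]methyl}cyclopent-2-en-1-yl]-6,10-dimethylundeca-5,9-dien-1-ol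
Conditions: 9-BBN (9-borabicyclo[3.3.1]nonane, 3 equiv), THF, 0 → 23 °C; then NaOH, H2O2, 0 °C
Reagents that add atoms: hydrogen peroxide, OO
Why: Anti-Markovnikov hydroboration–oxidation with a bulky borane that adds only to the 1,1-disubstituted alkene, C1′ being set by substrate control: in the reactive rotamer the C3–H lies in the alkene plane syn to the =CH2 group and the borane attacks the face on the C4H2 side, away from C2 and its CH2O–boron substituent, which should give the (S) centre.

Step 15
Reactants: 21 diol
Product: 22 bis(tert-butyldimethylsilyl) ether of 21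
Conditions: TBSCl, imidazole, DMF, 23 °C
Reagents that add atoms: tert-butyldimethylsilyl chloride, CC(C)(C)[Si](C)(C)Cl
Why: Standard silylation of both primary alcohols, so that the C1 oxygen can be handled alone.

Step 16
Reactants: 22 bis-silyl PMB ether
Product: 23 [(3R)-2-{[(tert-butyldimethylsilyl)oxy]methyl}-3-[(2S,5E)-1-[(tert-butyldimethylsilyl)oxy]-6,10-dimethylundeca-5,9-dien-2-yl]cyclopent-1-en-1-yl]methanol
Conditions: DDQ, CH2Cl2/pH 7 buffer, 0 °C
Reagents that add atoms: none
Why: Oxidative cleavage of the 4-methoxybenzyl ether by benzylic hydride abstraction and hydrolysis of the resulting oxocarbenium ion, with silyl ethers and isolated alkenes inert under buffered conditions.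

Step 17
Reactants: 23 allylic alcohol
Product: 24 [(3R)-2-{[(tert-butyldimethylsilyl)oxy]methyl}-3-[(2S,5E)-1-[(tert-butyldimethylsilyl)oxy]-6,10-dimethylundeca-5,9-dien-2-yl]cyclopent-1-en-1-yl]methyl acetate
Conditions: Ac2O, pyridine, DMAP (cat.), CH2Cl2, 0 → 23 °C
Reagents that add atoms: acetic anhydride, CC(=O)OC(C)=O
Why: DMAP-catalysed acetylation of the only free hydroxyl places the acetate on the C1 carbinol.

Step 18
Reactants: 24 bis-silyl acetate
Product: 25 [(3R)-2-(hydroxymethyl)-3-[(2S,5E)-1-hydroxy-6,10-dimethylundeca-5,9-dien-2-yl]cyclopent-1-en-1-yl]methyl acetate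
Conditions: HF·pyridine, pyridine, THF, 0 → 23 °C
Reagents that add atoms: none
Why: Buffered acidic fluoride removes both primary silyl ethers while the acetate survives and base-promoted acyl migration to the neighbouring carbinol is avoided; the diol is taken on without delay.

Step 19
Reactants: 25 diol monoacetate
Product: 26 [(3R)-2-formyl-3-[(2S,5E)-6,10-dimethyl-1-oxoundeca-5,9-dien-2-yl]cyclopent-1-en-1-yl]methyl acetate (target)
Conditions: Dess–Martin periodinane, NaHCO3, CH2Cl2, 0 → 23 °C
Reagents that add atoms: none
Why: Buffered hypervalent-iodine oxidation converts the allylic and the saturated primary alcohol to the enal and the α-branched aldehyde under near-neutral conditions that should not epimerise C1′ or disturb the allylic acetate.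

## Compound list

1 | (S)-(+)-carvone, (5S)-2-methyl-5-(prop-1-en-2-yl)cyclohex-2-en-1-one | CC1=CC[C@@H](CC1=O)C(C)=C | starting material
2 | (1S,4S,6S)-1-methyl-4-(prop-1-en-2-yl)-7-oxabicyclo[4.1.0]heptan-2-one | O=C1C[C@@H](C(C)=C)C[C@@H]2O[C@]12C | intermediate
3 | (2R,3S,5S)-2-chloro-3-hydroxy-2-methyl-5-(prop-1-en-2-yl)cyclohexan-1-one | O=C1C[C@@H](C(C)=C)C[C@H](O)[C@@]1(C)Cl | intermediate
4 | (2R,3S,5S)-3-[(tert-butyldimethylsilyl)oxy]-2-chloro-2-methyl-5-(prop-1-en-2-yl)cyclohexan-1-one | O=C1C[C@@H](C(C)=C)C[C@H](O[Si](C)(C)C(C)(C)C)[C@@]1(C)Cl | intermediate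
5 | 2-[(tert-butyldimethylsilyl)oxy]-1-methyl-4-(prop-1-en-2-yl)bicyclo[3.1.0]hexan-6-one, carbonyl bridge on the face of the isopropenyl group, methyl and silyloxy on the other face | O=C1[C@]2(C)[C@@H](O[Si](C)(C)C(C)(C)C)C[C@H](C(C)=C)[C@H]12 | intermediate
6 | methyl (1S,2R,3S,5S)-3-[(tert-butyldimethylsilyl)oxy]-2-methyl-5-(prop-1-en-2-yl)cyclopentane-1-carboxylate | C[C@@H]1[C@@H](C(=O)OC)[C@@H](C(C)=C)C[C@@H]1O[Si](C)(C)C(C)(C)C | intermediate
7 | methyl (1S,2R,3S,5S)-3-hydroxy-2-methyl-5-(prop-1-en-2-yl)cyclopentane-1-carboxylate | C[C@@H]1[C@@H](C(=O)OC)[C@@H](C(C)=C)C[C@@H]1O | intermediate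
8 | methyl (1S,2R,3S,5S)-3-(methanesulfonyloxy)-2-methyl-5-(prop-1-en-2-yl)cyclopentane-1-carboxylate | C[C@@H]1[C@@H](C(=O)OC)[C@@H](C(C)=C)C[C@@H]1OS(C)(=O)=O | intermediate
9 | methyl (5S)-2-methyl-5-(prop-1-en-2-yl)cyclopent-2-ene-1-carboxylate (C1 epimers) | CC1=CC[C@H](C(C)=C)C1C(=O)OC | intermediate
10 | methyl (5R)-2-methyl-5-(prop-1-en-2-yl)cyclopent-1-ene-1-carboxylate | CC1=C(C(=O)OC)[C@@H](C(C)=C)CC1 | intermediate
11 | lithium dienolate of 10, lithium methoxy[(5R)-2-methylidene-5-(prop-1-en-2-yl)cyclopentylidene]methanolate | [Li+].C=C1CC[C@H](C(C)=C)C1=C(OC)[O-] | intermediate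
12 | {methoxy[(5R)-2-methylidene-5-(prop-1-en-2-yl)cyclopentylidene]methoxy}trimethylsilane | C=C1CC[C@H](C(C)=C)C1=C(OC)O[Si](C)(C)C | intermediate
13 | methyl (5R)-2-(bromomethyl)-5-(prop-1-en-2-yl)cyclopent-1-ene-1-carboxylate | BrCC1=C(C(=O)OC)[C@@H](C(C)=C)CC1 | intermediate
14 | methyl (5R)-2-{[(4-methoxyphenyl)methoxy]methyl}-5-(prop-1-en-2-yl)cyclopent-1-ene-1-carboxylate | COc1ccc(COCC2=C(C(=O)OC)[C@@H](C(C)=C)CC2)cc1 | intermediate
15 | methyl (5S)-5-(3-chloroprop-1-en-2-yl)-2-{[(4-methoxyphenyl)methoxy]methyl}cyclopent-1-ene-1-carboxylate | COc1ccc(COCC2=C(C(=O)OC)[C@@H](C(=C)CCl)CC2)cc1 | intermediate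
16 | geranyl bromide, (2E)-1-bromo-3,7-dimethylocta-2,6-diene | CC(C)=CCC/C(C)=C/CBr | starting material
17 | geranyl phenyl sulfone, {[(2E)-3,7-dimethylocta-2,6-dien-1-yl]sulfonyl}benzene | CC(C)=CCC/C(C)=C/CS(=O)(=O)c1ccccc1 | intermediate
18 | α-lithio derivative of 17 | [Li+].CC(C)=CCC/C(C)=C/[CH-]S(=O)(=O)c1ccccc1 | intermediate
19 | methyl (5R)-5-[(5E)-4-(benzenesulfonyl)-6,10-dimethylundeca-1,5,9-trien-2-yl]-2-{[(4-methoxyphenyl)methoxy]methyl}cyclopent-1-ene-1-carboxylate (both epimers at the sulfonyl carbon) | COc1ccc(COCC2=C(C(=O)OC)[C@@H](C(=C)CC(/C=C(\C)CCC=C(C)C)S(=O)(=O)c3ccccc3)CC2)cc1 | intermediate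
20 | [(5R)-5-[(5E)-6,10-dimethylundeca-1,5,9-trien-2-yl]-2-{[(4-methoxyphenyl)methoxy]methyl}cyclopent-1-en-1-yl]methanol | COc1ccc(COCC2=C(CO)[C@@H](C(=C)CC/C=C(\C)CCC=C(C)C)CC2)cc1 | intermediate
21 | (2S,5E)-2-[(1R)-2-(hydroxymethyl)-3-{[(4-methoxyphenyl)methoxy]methyl}cyclopent-2-en-1-yl]-6,10-dimethylundeca-5,9-dien-1-ol | COc1ccc(COCC2=C(CO)[C@@H]([C@@H](CO)CC/C=C(\C)CCC=C(C)C)CC2)cc1 | intermediate
22 | bis(tert-butyldimethylsilyl) ether of 21, ring centre (R), side-chain centre (S) | COc1ccc(COCC2=C(CO[Si](C)(C)C(C)(C)C)[C@@H]([C@@H](CO[Si](C)(C)C(C)(C)C)CC/C=C(\C)CCC=C(C)C)CC2)cc1 | intermediate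
23 | [(3R)-2-{[(tert-butyldimethylsilyl)oxy]methyl}-3-[(2S,5E)-1-[(tert-butyldimethylsilyl)oxy]-6,10-dimethylundeca-5,9-dien-2-yl]cyclopent-1-en-1-yl]methanol | OCC1=C(CO[Si](C)(C)C(C)(C)C)[C@@H]([C@@H](CO[Si](C)(C)C(C)(C)C)CC/C=C(\C)CCC=C(C)C)CC1 | intermediate
24 | [(3R)-2-{[(tert-butyldimethylsilyl)oxy]methyl}-3-[(2S,5E)-1-[(tert-butyldimethylsilyl)oxy]-6,10-dimethylundeca-5,9-dien-2-yl]cyclopent-1-en-1-yl]methyl acetate | CC(=O)OCC1=C(CO[Si](C)(C)C(C)(C)C)[C@@H]([C@@H](CO[Si](C)(C)C(C)(C)C)CC/C=C(\C)CCC=C(C)C)CC1 | intermediate
25 | [(3R)-2-(hydroxymethyl)-3-[(2S,5E)-1-hydroxy-6,10-dimethylundeca-5,9-dien-2-yl]cyclopent-1-en-1-yl]methyl acetate | CC(=O)OCC1=C(CO)[C@@H]([C@@H](CO)CC/C=C(\C)CCC=C(C)C)CC1 | intermediate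
26 | [(3R)-2-formyl-3-[(2S,5E)-6,10-dimethyl-1-oxoundeca-5,9-dien-2-yl]cyclopent-1-en-1-yl]methyl acetate | CC(=O)OCC1=C(C=O)[C@@H]([C@@H](C=O)CC/C=C(\C)CCC=C(C)C)CC1 | target

## Step count and risks

Total step count: 19. Longest linear sequence: 18 steps (steps 1–10 and 12–19 from 1; step 11 is the one-step side branch from 16).

Steps most likely to fail:

1. Step 14. The facial selectivity at C1′ may be poor, because the two ring neighbours of C3 differ only moderately and a second rotamer of the alkene would deliver the epimer. The fallback replaces substrate control by catalyst control. It sets out from 20, which is silylated (TBSCl, imidazole) to the mono-silyl ether F1. F1 is hydroborated with pinacolborane under a copper hydride catalyst made from CuCl, NaOt-Bu and DTBM-SEGPHOS (the ligand enantiomer that gives the (S) centre) to the pinacol boronate F2. Oxidation (NaOH, H2O2) gives the primary alcohol F3, and a second silylation brings the material back to the route at 22.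

2. Step 8. The electrophile may attack the α-carbon of the dienolate instead of the terminal carbon, or bromination may be unselective. The fallback uses the intrinsic α-reactivity of the lithium dienolate followed by an allylic transposition. It sets out from 10, which is deprotonated with LiN(i-Pr)2 and hydroxylated with 2-(benzenesulfonyl)-3-phenyloxaziridine to the tertiary α-hydroxy ester F4. PBr3 in Et2O then replaces the hydroxyl with allylic shift (SN2′), which moves the alkene into conjugation and returns to the route at 13.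

3. Step 7. The elimination may run toward C4 instead of C2, for example if the anti-periplanar C2–H is not available, and that alkene cannot be brought into conjugation. The fallback fixes the position of the alkene through an enol derivative and does not depend on the configuration at C2. It sets out from 7, which is oxidised (Dess–Martin periodinane) to the ketone F5. Triflation under equilibrating conditions (Tf2O, 2,6-di-tert-butyl-4-methylpyridine) gives the more substituted enol triflate F6. Reduction with Pd(OAc)2, PPh3, HCO2H and n-Bu3N returns to the route at 9, which DBU conjugates to 10 as in step 7.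

Further compounds
F1 | step 14 | tert-butyldimethylsilyl ether of 20 | COc1ccc(COCC2=C(CO[Si](C)(C)C(C)(C)C)[C@@H](C(=C)CC/C=C(\C)CCC=C(C)C)CC2)cc1
F2 | step 14 | pinacol boronate at the C1′ methylene carbon, ring centre (R), side-chain centre as in 21 | COc1ccc(COCC2=C(CO[Si](C)(C)C(C)(C)C)[C@@H]([C@@H](CB3OC(C)(C)C(C)(C)O3)CC/C=C(\C)CCC=C(C)C)CC2)cc1
F3 | step 14 | mono-silyl ether of 21 with the side-chain primary alcohol free | COc1ccc(COCC2=C(CO[Si](C)(C)C(C)(C)C)[C@@H]([C@@H](CO)CC/C=C(\C)CCC=C(C)C)CC2)cc1
F4 | step 8 | methyl 1-hydroxy-2-methylidene-5-(prop-1-en-2-yl)cyclopentane-1-carboxylate (C5 as in 10, C1 epimers) | C=C1CC[C@H](C(C)=C)C1(O)C(=O)OC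
F5 | step 7 | methyl 2-methyl-3-oxo-5-(prop-1-en-2-yl)cyclopentane-1-carboxylate (configuration as in 7) | C[C@@H]1[C@@H](C(=O)OC)[C@@H](C(C)=C)CC1=O
F6 | step 7 | methyl 2-methyl-5-(prop-1-en-2-yl)-3-(trifluoromethanesulfonyloxy)cyclopent-2-ene-1-carboxylate (C5 as in 7, C1 epimers) | CC1=C(OS(=O)(=O)C(F)(F)F)C[C@H](C(C)=C)C1C(=O)OC
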